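**Retrosynthetic overview**
- The C10–Cl is installed last by α-chlorination of the enone. The 5,6-diacetates come from a δ-lactone (masking O5) plus a free C6–OH, which is needed earlier as a stereo-relay.
- The C12 carbinol comes from α-selective (Z)-oct-2-enyl addition to a C12 ketone, anti to the α-chain, followed by allylic oxidation at C9 (1,3-carbonyl transposition).
- The cyclopentenone, the only carbocycle, is made from a 2-alkylfuran by one-pot photooxygenation and a hydroxyl-templated Piancatelli-type 4π closure (C8–C9 bond), relaying C6 to C8.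
- The furan/α-chain precursor comes from dimethyl 2,3-O-isopropylidene-L-tartrate by two Ni-electrocatalytic decarboxylative C(sp3)–C(sp3) couplings: C6–C7 with 3-(2-furyl)propanoic acid and C4–C5 with monomethyl glutarate.
- Ring order: temporary δ-lactone, then cyclopentenone.

Assumption: the target is taken exactly as the given SMILES, i.e. (5S,6S,8R,12S) with 14Z. Prostanoid numbering is used: C1 ester, C5/C6 acetoxy carbons, C8 ring CH, C9 C=O, C10 C–Cl, C12 carbinol, C13–C20 octenyl. In the target the 12-OH is cis to the α-chain and the octenyl group is trans to it.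

**Step 1**
Reactants: 1, dimethyl (4R,5R)-2,2-dimethyl-1,3-dioxolane-4,5-dicarboxylate (from L-tartaric acid)
Product: 2, (4R,5R)-5-(methoxycarbonyl)-2,2-dimethyl-1,3-dioxolane-4-carboxylic acid
Conditions: KOH (1.0 equiv), MeOH, 0 °C to rt; then H3O+
Reagents that add atoms: potassium hydroxide, [K+].[OH-]
Why: Statistical mono-saponification of a C2-symmetric diester gives a single monoacid whichever ester reacts, and the trans-dioxolane is the thermodynamic isomer so no stereochemistry is at risk.

**Step 2**
Reactants: 2 (monoacid); 3, 3-(furan-2-yl)propanoic acid (3 equiv)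
Product: 4, methyl (4R,5S)-5-[2-(furan-2-yl)ethyl]-2,2-dimethyl-1,3-dioxolane-4-carboxylate
Conditions: NHPI, DIC (redox-active esters formed in situ); NiCl2·6H2O/2,2′:6′,2″-terpyridine (20 mol %), AgNO3 (0.3 equiv), Mg(+)/RVC(−), NMP, rt, constant current
Reagents that add atoms: none
Why: Ni-electrocatalytic doubly decarboxylative sp3–sp3 cross-coupling of redox-active esters forms C6–C7, and the dioxolanyl radical/Ni intermediate is captured trans to the neighbouring ester, so C6 is reset under control of the tartrate-derived C5.

**Step 3**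
Reactants: 4
Product: 5, (4R,5S)-5-[2-(furan-2-yl)ethyl]-2,2-dimethyl-1,3-dioxolane-4-carboxylic acid
Conditions: LiOH·H2O, THF/H2O, 0 °C; then mild H3O+
Reagents that add atoms: lithium hydroxide, [Li+].[OH-]
Why: Ordinary ester saponification; any epimerisation α to the carboxylate would only return the favoured trans-dioxolane.

**Step 4**
Reactants: 5; 6, 5-methoxy-5-oxopentanoic acid (monomethyl glutarate, 3 equiv)
Product: 7, methyl 4-{(4S,5S)-5-[2-(furan-2-yl)ethyl]-2,2-dimethyl-1,3-dioxolan-4-yl}butanoate
Conditions: NHPI, DIC; NiCl2·6H2O/terpyridine (20 mol %), AgNO3, Mg(+)/RVC(−), NMP, rt, constant current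
Reagents that add atoms: none
Why: A second Ni-electrocatalytic decarboxylative sp3–sp3 coupling forms C4–C5 with the new substituent again trans on the dioxolane (C5 set by C6), giving the (5S,6S)-threo diol pattern of the target.

**Step 5**
Reactants: 7
Product: 8, (6S)-6-[(1S)-3-(furan-2-yl)-1-hydroxypropyl]oxan-2-one
Conditions: PPTS, MeOH, 45 °C; then PhMe, 60 °C (−MeOH)
Reagents that add atoms: none
Why: Acetonide methanolysis followed by acid-catalysed lactonisation, in which the 5-OH closes the favoured six-membered δ-lactone, so O5 is masked and only the C6–OH stays free; 2-alkylfurans tolerate PPTS.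

**Step 6**
Reactants: 8
Product: 9, (4R,5S)-4-hydroxy-5-{(2S)-2-hydroxy-2-[(2S)-6-oxooxan-2-yl]ethyl}cyclopent-2-en-1-one (in equilibrium with its cis-fused bicyclic hemiketal). Here the ring C=O is C12, the ring CH–OH is C9, and the 9-OH is trans to the side chain on C8.
Conditions: O2, methylene blue (1 mol %), white LEDs, CH2Cl2, −40 to 0 °C; Me2S; then Dy(OTf)3 (10 mol %), MeCN/H2O (20:1), rt
Reagents that add atoms: dioxygen, O=O (one O retained as the C9–OH); water, O (may supply or exchange the ketone oxygen)
Why: Proposed new method: singlet-oxygen [4+2] addition to the furan gives an endoperoxide that the C6–OH opens at the substituted carbon (known spiroketalisation of γ-hydroxyalkylfurans), and after Me2S reduction the acid ionises the spiro-hemiketal to a cyclic oxocarbenium/2-alkoxy-(Z)-dienal (a 2,3-dihydrofuran enol ether O6–C12=C8) whose protonated aldehyde undergoes a Piancatelli-type conrotatory 4π closure forming C8–C9; because C8 is held in the dihydrofuran, the bond forms on the face anti to the C6 substituent (the 1,3-anti bias seen in alkylation of γ-substituted butyrolactone enolates), which is the target C8 configuration, with the aldehyde oxygen "outside" so the 9-OH is trans, and water then releases the ketone and C6–OH; the closest known reactions are the Piancatelli rearrangement of 2-furylcarbinols, the iso-Nazarov cyclisation of (Z)-dienals and the photooxygenation/aldol route from 2-alkylfurans to 4-hydroxycyclopentenones, none of which uses a tethered hydroxyl to relay chirality.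

**Step 7**
Reactants: 10, (Z)-oct-2-en-1-ol
Product: 11, (Z)-1-chlorooct-2-ene
Conditions: NCS, Me2S, CH2Cl2, −20 to 0 °C
Reagents that add atoms: N-chlorosuccinimide, ClN1C(=O)CCC1=O
Why: Corey–Kim allylic chlorination is an SN2 displacement of the alkoxysulfonium, so there is no allylic transposition and the Z geometry is kept.

**Step 8**
Reactants: 9; 11 (as its barium reagent, about 4.5 equiv)
Product: 12, (6S)-6-{(1S)-2-[(1S,2R,5R)-2,5-dihydroxy-2-[(Z)-oct-2-en-1-yl]cyclopent-3-en-1-yl]-1-hydroxyethyl}oxan-2-one
Conditions: 11, Rieke Ba (BaI2, lithium biphenylide), THF, −78 °C; then 9, −78 °C; aq. NH4Cl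
Reagents that add atoms: none
Why: Allylbarium reagents add 1,2 to ketones at the α-carbon with retention of Z geometry; two equivalents are consumed by the OH groups, and attack on the C12 ketone occurs anti to the adjacent C8 side chain (the face also carrying the C9 alkoxide), placing octenyl trans and 12-OH cis to the α-chain; the ketone reacts faster than the lactone at −78 °C.

**Step 9**
Reactants: 12
Product: 13, (6S)-6-{(1S)-1-hydroxy-2-[(1R,2R)-2-hydroxy-2-[(Z)-oct-2-en-1-yl]-5-oxocyclopent-3-en-1-yl]ethyl}oxan-2-one
Conditions: activated MnO2, CH2Cl2, rt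
Reagents that add atoms: none
Why: MnO2 oxidises only the secondary allylic C9–OH (the tertiary C12–OH and non-allylic C6–OH are inert), completing the carbonyl transposition and removing the temporary C9 stereocentre; C8 is already in its thermodynamic configuration (trans to octenyl).

**Step 10**
Reactants: 13
Product: 14, methyl (5S,6S)-5,6-diacetoxy-7-[(1R,2R)-2-hydroxy-2-[(Z)-oct-2-en-1-yl]-5-oxocyclopent-3-en-1-yl]heptanoate
Conditions: CSA (0.2 equiv), MeOH, 0 °C to rt; pyridine quench, concentrate; Ac2O, pyridine, rt
Reagents that add atoms: methanol, CO; acetic anhydride, CC(=O)OC(C)=O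
Why: Acid-catalysed methanolysis opens the δ-lactone to the methyl 5-hydroxy ester, and Ac2O/pyridine without DMAP then acetylates the two secondary alcohols while leaving the tertiary allylic C12–OH free.

**Step 11**
Reactants: 14
Product: 15, methyl (5S,6S)-5,6-diacetoxy-7-[(1R,2S)-4-chloro-2-hydroxy-2-[(Z)-oct-2-en-1-yl]-5-oxocyclopent-3-en-1-yl]heptanoate
Conditions: PhICl2 (1.1 equiv), pyridine, CH2Cl2, 0 °C, dark
Reagents that add atoms: (dichloroiodo)benzene, ClI(Cl)c1ccccc1
Why: Pyridine-mediated α-chlorination of the enone (conjugate addition, chlorination, elimination) puts Cl only at C10; the isolated Z-alkene should react more slowly under ionic, dark conditions, though this selectivity is not assured.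

**Compound list**
1 | dimethyl (4R,5R)-2,2-dimethyl-1,3-dioxolane-4,5-dicarboxylate | COC(=O)[C@@H]1OC(C)(C)O[C@H]1C(=O)OC | starting material
2 | (4R,5R)-5-(methoxycarbonyl)-2,2-dimethyl-1,3-dioxolane-4-carboxylic acid | OC(=O)[C@@H]1OC(C)(C)O[C@H]1C(=O)OC | intermediate
3 | 3-(furan-2-yl)propanoic acid | OC(=O)CCc1ccco1 | starting material
4 | methyl (4R,5S)-5-[2-(furan-2-yl)ethyl]-2,2-dimethyl-1,3-dioxolane-4-carboxylate | o1cccc1CC[C@@H]2OC(C)(C)O[C@H]2C(=O)OC | intermediate
5 | (4R,5S)-5-[2-(furan-2-yl)ethyl]-2,2-dimethyl-1,3-dioxolane-4-carboxylic acid | o1cccc1CC[C@@H]2OC(C)(C)O[C@H]2C(=O)O | intermediate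
6 | 5-methoxy-5-oxopentanoic acid (monomethyl glutarate) | COC(=O)CCCC(=O)O | starting material
7 | methyl 4-{(4S,5S)-5-[2-(furan-2-yl)ethyl]-2,2-dimethyl-1,3-dioxolan-4-yl}butanoate | o1cccc1CC[C@@H]2OC(C)(C)O[C@H]2CCCC(=O)OC | intermediate
8 | (6S)-6-[(1S)-3-(furan-2-yl)-1-hydroxypropyl]oxan-2-one | o1cccc1CC[C@H](O)[C@@H]2CCCC(=O)O2 | intermediate
9 | (4R,5S)-4-hydroxy-5-{(2S)-2-hydroxy-2-[(2S)-6-oxooxan-2-yl]ethyl}cyclopent-2-en-1-one | O=C1C=C[C@@H](O)[C@@H]1C[C@H](O)[C@@H]2CCCC(=O)O2 | intermediate
10 | (Z)-oct-2-en-1-ol | CCCCC/C=C\CO | starting material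
11 | (Z)-1-chlorooct-2-ene | CCCCC/C=C\CCl | intermediate
12 | (6S)-6-{(1S)-2-[(1S,2R,5R)-2,5-dihydroxy-2-[(Z)-oct-2-en-1-yl]cyclopent-3-en-1-yl]-1-hydroxyethyl}oxan-2-one | CCCCC/C=C\C[C@@]1(O)C=C[C@@H](O)[C@@H]1C[C@H](O)[C@@H]2CCCC(=O)O2 | intermediate
13 | (6S)-6-{(1S)-1-hydroxy-2-[(1R,2R)-2-hydroxy-2-[(Z)-oct-2-en-1-yl]-5-oxocyclopent-3-en-1-yl]ethyl}oxan-2-one | CCCCC/C=C\C[C@@]1(O)C=CC(=O)[C@@H]1C[C@H](O)[C@@H]2CCCC(=O)O2 | intermediate
14 | methyl (5S,6S)-5,6-diacetoxy-7-[(1R,2R)-2-hydroxy-2-[(Z)-oct-2-en-1-yl]-5-oxocyclopent-3-en-1-yl]heptanoate | CCCCC/C=C\C[C@@]1(O)C=CC(=O)[C@@H]1C[C@H](OC(C)=O)[C@H](CCCC(=O)OC)OC(C)=O | intermediate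
15 | methyl (5S,6S)-5,6-diacetoxy-7-[(1R,2S)-4-chloro-2-hydroxy-2-[(Z)-oct-2-en-1-yl]-5-oxocyclopent-3-en-1-yl]heptanoate | CCCCC/C=C\C[C@@]1(O)C=C(Cl)C(=O)[C@@H]1C[C@H](OC(C)=O)[C@H](CCCC(=O)OC)OC(C)=O | target

**Step count**
Total steps: 11. Longest linear sequence: 10 (steps 1–6 and 8–11; step 7 is a one-step side branch).

**Steps most likely to fail, with fallbacks**
1. Step 6 (proposed new templated photooxygenation/4π cyclisation). The risks are modest facial selectivity, competing oxa-Michael addition of the C6–OH, and Z-to-E isomerisation of the enal. Fallback, using known chemistry only: drop the internal relay and build the ring from (R)-4-(tert-butyldimethylsilyloxy)cyclopent-2-enone, obtainable from the chiral pool by literature routes. Add the (Z)-octenyl unit 1,2 and anti to the OTBS group, desilylate and oxidise with MnO2 to the 4-hydroxy-4-octenylcyclopentenone. Then join C7–C8 by aldol/dehydration with the tartrate-derived C7 aldehyde and conjugate reduction of the exocyclic enone (C8 protonates to place the α-chain trans to octenyl), and chlorinate last.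
2. Step 8 (allylbarium addition in the presence of two free OH groups and a lactone, where α/γ and facial selectivity both matter). Fallback: introduce the chain as an alkyne. Add the allenyltitanium reagent from 2-octyne (n-BuLi, then Ti(OiPr)4) to the ketone to give the homopropargylic tertiary alcohol, then set the Z-alkene by Lindlar semi-hydrogenation.
3. Step 11 (electrophilic chlorination next to an isolated Z-alkene). Fallback: avoid electrophilic chlorine altogether. Epoxidise the enone of 14 nucleophilically (t-BuOOH, DBU), then open and dehydrate with anhydrous HCl so chloride acts as the nucleophile. Alternatively, carry the chlorine from the start by using 3-(4-chlorofuran-2-yl)propanoic acid in step 2, so the transposition in steps 8–9 delivers the α-chloroenone directly.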